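**Retrosynthetic overview**

- Feature: in ring B, the O1–C2 bond ties the C8a phenol oxygen of ring A to the carbon β to the C4 ketone. C2, the only stereocentre, is therefore the β-carbon of an aryl enone and can be created as ring B closes.
- Disconnections, backwards: O5/O8 benzyl ethers (hydrogenolysis); C3–CO2tBu (acidolysis, decarboxylation); O1–C2 (catalytic enantioselective 6-endo oxa-Michael closure); C2=C3 (Knoevenagel, hexadecanal); C3–C4 (acetate aldol, oxidation); C4–C4a (ortho-formylation of 2,5-bis(benzyloxy)phenol).
- Ring order: ring A is bought as 2,5-dihydroxybenzaldehyde. Ring B is the only ring made, and it closes in the key step.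
- Benzyl, not methyl, ethers guard O5 and O8. Oxidative demethylation with (NH4)2Ce(NO3)6 would pass through the chromane-4,5,8-trione, a tautomer of the achiral 5,8-dihydroxychromone in which O1 is also a good leaving group; hydrogenolysis is neutral.
- The C8a oxygen stays silylated until the alkene is in place. An alkylidene made from an aliphatic aldehyde next to a free phenol would close without control under the amine catalyst of the condensation.

Key step: step 9

Assumption: the sense of induction cannot be fixed from first principles, so the quinidine-derived thiourea is taken to give 2R; if the first run shows the opposite sense, the quinine-derived pseudoenantiomer is used and nothing else changes.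

**Step 1**
Reactants: 1 2,5-dihydroxybenzaldehyde
Product: 2 2,5-bis(benzyloxy)benzaldehyde
Conditions: BnBr, K2CO3, DMF, 60 °C
Reagents that add atoms: benzyl bromide, BrCc1ccccc1
Why: Williamson ether synthesis: both phenoxides displace bromide from the primary benzylic halide, and gentle heating overcomes the hydrogen bond of the 2-OH to the aldehyde.

**Step 2**
Reactants: 2 2,5-bis(benzyloxy)benzaldehyde
Product: 4 2,5-bis(benzyloxy)phenol, via 2,5-bis(benzyloxy)phenyl formate 3 (not isolated)
Conditions: mCPBA, CH2Cl2, rt; aq. NaHCO3 wash; then K2CO3 (cat.), MeOH, rt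
Reagents that add atoms: 3-chloroperoxybenzoic acid (mCPBA), OOC(=O)c1cccc(Cl)c1
Why: Baeyer–Villiger oxidation in which the electron-rich aryl group migrates rather than hydride, chosen over an alkaline H2O2 Dakin oxidation because the ring has no free ortho or para hydroxyl group, followed by base-catalysed transesterification of the labile aryl formate 3.

**Step 3**
Reactants: 4 2,5-bis(benzyloxy)phenol
Product: 6 3,6-bis(benzyloxy)-2-hydroxybenzaldehyde, via 3,6-bis(benzyloxy)-2-(hydroxymethyl)phenol 5 (not isolated)
Conditions: MgCl2, Et3N, (CH2O)n, MeCN, reflux; 1 M HCl work-up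
Reagents that add atoms: paraformaldehyde (reacts as formaldehyde), C=O
Why: Casnati–Skattebøl ortho-formylation: the magnesium phenoxide delivers coordinated formaldehyde to the only free ortho carbon (the other bears OBn, and the para position is not reached through the chelate), and the benzylic alkoxide of 5 passes hydride to a second formaldehyde in an Oppenauer-type oxidation.

**Step 4**
Reactants: 6 3,6-bis(benzyloxy)-2-hydroxybenzaldehyde
Product: 7 3,6-bis(benzyloxy)-2-(tert-butyldimethylsilyloxy)benzaldehyde
Conditions: TBSCl, imidazole, DMF, rt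
Reagents that add atoms: tert-butyldimethylsilyl chloride, CC(C)(C)[Si](C)(C)Cl
Why: Imidazole-promoted silylation of a phenol, well known for 3-alkoxysalicylaldehydes, which installs a mask for the future O1 that withstands enolates, periodinane and amine salts and can later be removed without base.

**Step 5**
Reactants: 7 3,6-bis(benzyloxy)-2-(tert-butyldimethylsilyloxy)benzaldehyde; 8 tert-butyl acetate
Product: 10 tert-butyl 3-[3,6-bis(benzyloxy)-2-(tert-butyldimethylsilyloxy)phenyl]-3-hydroxypropanoate (racemic), via lithium enolate of tert-butyl acetate 9 (not isolated)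
Conditions: 8, LiN(iPr)2, THF, −78 °C; then 7, −78 °C; AcOH quench at −78 °C
Reagents that add atoms: none
Why: Aldol addition of a preformed lithium ester enolate to a non-enolisable aldehyde; the carbinol centre is formed racemic and is erased in step 6, and the quench at −78 °C forestalls migration of the silyl group from the phenol oxygen to the aldolate oxygen.

**Step 6**
Reactants: 10 tert-butyl 3-[3,6-bis(benzyloxy)-2-(tert-butyldimethylsilyloxy)phenyl]-3-hydroxypropanoate
Product: 11 tert-butyl 3-[3,6-bis(benzyloxy)-2-(tert-butyldimethylsilyloxy)phenyl]-3-oxopropanoate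
Conditions: Dess–Martin periodinane, CH2Cl2, 0 °C to rt
Reagents that add atoms: none
Why: Dess–Martin oxidation of a secondary benzylic alcohol, mild enough to spare the aryl silyl ether, the benzyl ethers and the tert-butyl ester and free of the base that would cause retro-aldol cleavage.

**Step 7**
Reactants: 11 tert-butyl 3-[3,6-bis(benzyloxy)-2-(tert-butyldimethylsilyloxy)phenyl]-3-oxopropanoate; 12 hexadecanal
Product: 13 tert-butyl (E)-2-[3,6-bis(benzyloxy)-2-(tert-butyldimethylsilyloxy)benzoyl]octadec-2-enoate
Conditions: piperidine (10 mol %), AcOH (10 mol %), 4 Å molecular sieves, toluene, 0 °C to rt; chromatography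
Reagents that add atoms: none
Why: Knoevenagel condensation by way of the piperidinium ion of the aldehyde and loss of piperidine from the Mannich-type adduct; with the neighbouring oxygen silylated the product cannot cyclise, the E isomer (chain cis to the twisted aroyl group, ester coplanar with the alkene) should prevail, and any Z isomer is removed by chromatography.

**Step 8**
Reactants: 13 tert-butyl (E)-2-[3,6-bis(benzyloxy)-2-(tert-butyldimethylsilyloxy)benzoyl]octadec-2-enoate
Product: 14 tert-butyl (E)-2-[3,6-bis(benzyloxy)-2-hydroxybenzoyl]octadec-2-enoate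
Conditions: Et3N·3HF, THF, 0 °C; cold water wash, no chromatography, used at once
Reagents that add atoms: none
Why: Fluoride-induced cleavage of an aryl silyl ether, made easy by the ortho acyl group that stabilises the leaving aryloxide, in a weakly acidic medium that holds neither free amine nor persistent phenoxide, so that the hydrogen-bonded neutral phenol should survive long enough to be carried cold into step 9.

**Step 9**
Reactants: 14 tert-butyl (E)-2-[3,6-bis(benzyloxy)-2-hydroxybenzoyl]octadec-2-enoate
Product: 15 tert-butyl (2R,3R)-5,8-bis(benzyloxy)-4-oxo-2-pentadecylchromane-3-carboxylate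
Conditions: 1-[3,5-bis(trifluoromethyl)phenyl]-3-[(9R)-6′-methoxycinchonan-9-yl]thiourea (quinidine-derived, 10 mol %), toluene (0.05 M), −25 °C; cold 1 M HCl wash
Reagents that add atoms: none
Why: The quinuclidine nitrogen of the catalyst takes the proton of the C8a-OH while the thiourea N–H bonds hold the ketone and ester carbonyls of the alkylidene 1,3-dicarbonyl unit, and the phenoxide oxygen then attacks the alkylidene carbon to give a hydrogen-bonded enolate that is protonated at C3. The reaction type is the bifunctional amine–thiourea catalysed intramolecular oxa-Michael addition of 2-hydroxyaryl alkylidene β-keto esters, established for aryl- and alkyl-substituted alkylidenes. Ring B closes in the 6-endo-trig mode, forming O1–C2. C2 is set by the catalyst, which exposes one face of the E alkene to the tethered oxygen, whereas C3 is acidic and equilibrates through the enol to the trans (3R) arrangement with chain and ester both pseudo-equatorial. The step needs the catalysed path to outrun uncatalysed closure and ring opening, which is secured by the low temperature, the non-polar solvent, the absence of any other base in 14 and the enolisable β-keto ester product that resists E1cB reversal. Site selectivity is secured by the substrate, because O5 and O8 are benzylated and only the C8a oxygen is free.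

**Step 10**
Reactants: 15 tert-butyl (2R,3R)-5,8-bis(benzyloxy)-4-oxo-2-pentadecylchromane-3-carboxylate
Product: 17 (R)-5,8-bis(benzyloxy)-2-pentadecylchroman-4-one, via (2R,3R)-5,8-bis(benzyloxy)-4-oxo-2-pentadecylchromane-3-carboxylic acid 16 (not isolated)
Conditions: TsOH·H2O (30 mol %), toluene, 80 °C
Reagents that add atoms: none
Why: Acid-catalysed E1 cleavage of the tert-butyl ester and thermal decarboxylation of β-keto acid 16 through a cyclic six-membered transition state, which deletes the C3 centre while C2 is safe because no enolate for an E1cB ring opening arises in acid.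

**Step 11**
Reactants: 17 (R)-5,8-bis(benzyloxy)-2-pentadecylchroman-4-one
Product: 18 (R)-5,8-dihydroxy-2-pentadecylchroman-4-one (target)
Conditions: H2 (1 atm), 10% Pd/C, EtOAc, rt; filtration under argon
Reagents that add atoms: none
Why: Catalytic hydrogenolysis of aryl benzyl ethers, a neutral reaction routinely used on flavanones and chromanones, which leaves the hydrogen-bonded C4 ketone and the C2 centre untouched; air is excluded on work-up because the product is a hydroquinone.

**Compound list**

1 | 2,5-dihydroxybenzaldehyde | O=Cc1cc(O)ccc1O | starting material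
2 | 2,5-bis(benzyloxy)benzaldehyde | O=Cc1cc(OCc2ccccc2)ccc1OCc1ccccc1 | intermediate
3 | 2,5-bis(benzyloxy)phenyl formate (not isolated) | O=COc1cc(OCc2ccccc2)ccc1OCc1ccccc1 | intermediate
4 | 2,5-bis(benzyloxy)phenol | Oc1cc(OCc2ccccc2)ccc1OCc1ccccc1 | intermediate
5 | 3,6-bis(benzyloxy)-2-(hydroxymethyl)phenol (present as its magnesium salt, not isolated) | OCc1c(O)c(OCc2ccccc2)ccc1OCc1ccccc1 | intermediate
6 | 3,6-bis(benzyloxy)-2-hydroxybenzaldehyde | O=Cc1c(O)c(OCc2ccccc2)ccc1OCc1ccccc1 | intermediate
7 | 3,6-bis(benzyloxy)-2-(tert-butyldimethylsilyloxy)benzaldehyde | O=Cc1c(O[Si](C)(C)C(C)(C)C)c(OCc2ccccc2)ccc1OCc1ccccc1 | intermediate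
8 | tert-butyl acetate | CC(=O)OC(C)(C)C | starting material
9 | lithium enolate of tert-butyl acetate (not isolated) | [Li+].C=C([O-])OC(C)(C)C | intermediate
10 | tert-butyl 3-[3,6-bis(benzyloxy)-2-(tert-butyldimethylsilyloxy)phenyl]-3-hydroxypropanoate (racemic) | CC(C)(C)OC(=O)CC(O)c1c(O[Si](C)(C)C(C)(C)C)c(OCc2ccccc2)ccc1OCc1ccccc1 | intermediate
11 | tert-butyl 3-[3,6-bis(benzyloxy)-2-(tert-butyldimethylsilyloxy)phenyl]-3-oxopropanoate | CC(C)(C)OC(=O)CC(=O)c1c(O[Si](C)(C)C(C)(C)C)c(OCc2ccccc2)ccc1OCc1ccccc1 | intermediate
12 | hexadecanal | CCCCCCCCCCCCCCCC=O | starting material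
13 | tert-butyl (E)-2-[3,6-bis(benzyloxy)-2-(tert-butyldimethylsilyloxy)benzoyl]octadec-2-enoate | CCCCCCCCCCCCCCC/C=C(/C(=O)OC(C)(C)C)C(=O)c1c(O[Si](C)(C)C(C)(C)C)c(OCc2ccccc2)ccc1OCc1ccccc1 | intermediate
14 | tert-butyl (E)-2-[3,6-bis(benzyloxy)-2-hydroxybenzoyl]octadec-2-enoate | CCCCCCCCCCCCCCC/C=C(/C(=O)OC(C)(C)C)C(=O)c1c(O)c(OCc2ccccc2)ccc1OCc1ccccc1 | intermediate
15 | tert-butyl (2R,3R)-5,8-bis(benzyloxy)-4-oxo-2-pentadecylchromane-3-carboxylate | CCCCCCCCCCCCCCC[C@@H]1[C@@H](C(=O)OC(C)(C)C)C(=O)c2c(OCc3ccccc3)ccc(OCc3ccccc3)c2O1 | intermediate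
16 | (2R,3R)-5,8-bis(benzyloxy)-4-oxo-2-pentadecylchromane-3-carboxylic acid (not isolated) | CCCCCCCCCCCCCCC[C@@H]1[C@@H](C(O)=O)C(=O)c2c(OCc3ccccc3)ccc(OCc3ccccc3)c2O1 | intermediate
17 | (R)-5,8-bis(benzyloxy)-2-pentadecylchroman-4-one | CCCCCCCCCCCCCCC[C@@H]1CC(=O)c2c(OCc3ccccc3)ccc(OCc3ccccc3)c2O1 | intermediate
18 | (R)-5,8-dihydroxy-2-pentadecylchroman-4-one | CCCCCCCCCCCCCCC[C@@H]1CC(=O)c2c(O)ccc(O)c2O1 | target

**Step count**

Total step count: 11. Longest linear sequence: 11 steps (1 to 18).

**Steps most likely to fail**

1. **Step 9.** Enantiofacial selectivity may be eroded by competing uncatalysed closure, by closure of residual Z alkene or by reversible ring opening.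
   - The fallback replaces asymmetric induction by resolution. It sets out from 17 of insufficient enantiomeric purity and comes back at 17.
   - Such material also holds (S)-5,8-bis(benzyloxy)-2-pentadecylchroman-4-one F1.
   - Asymmetric transfer hydrogenation with RuCl(p-cymene)[(R,R)-TsDPEN] in HCO2H/Et3N is stopped at partial conversion and so run as a kinetic resolution.
   - Hydride is delivered anti to the C2 chain, and a catalyst that prefers the 4R alcohol should reduce F1 faster, to the cis alcohol (2S,4R)-5,8-bis(benzyloxy)-2-pentadecylchroman-4-ol F2.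
   - Chromatographic removal of F2 returns enriched 17 for step 11.

2. **Step 8.** The ring may close early and without control while the phenol is unmasked or during work-up and concentration.
   - The fallback merges condensation and closure in one flask. It sets out from 11 and comes back at 15.
   - The silyl group is removed first, where no acceptor is present, with Et3N·3HF in THF. This gives tert-butyl 3-[3,6-bis(benzyloxy)-2-hydroxyphenyl]-3-oxopropanoate F3.
   - F3, 12, the thiourea of step 9 (20 mol %) and 4 Å molecular sieves are then stirred in toluene at 0 °C.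
   - 14 then arises slowly by base-catalysed aldol condensation and is closed by the chiral catalyst as soon as it appears, with no achiral amine present.

3. **Step 7.** Several processes threaten this step under the amine catalyst:
   - migration of the double bond out of conjugation;
   - Michael addition of a second β-keto ester;
   - self-condensation of the aldehyde;
   - loss of the silyl group;
   - poor E/Z control.

   The fallback makes the alkene by elimination instead of condensation. It sets out from 11 and comes back at 13.
   - C-alkylation of 11 with 1-iodohexadecane (K2CO3, DMF) gives tert-butyl 2-[3,6-bis(benzyloxy)-2-(tert-butyldimethylsilyloxy)benzoyl]octadecanoate F4.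
   - NaH and then PhSeBr in THF at 0 °C give tert-butyl 2-[3,6-bis(benzyloxy)-2-(tert-butyldimethylsilyloxy)benzoyl]-2-(phenylselanyl)octadecanoate F5.
   - H2O2 in CH2Cl2 at 0 °C gives tert-butyl 2-[3,6-bis(benzyloxy)-2-(tert-butyldimethylsilyloxy)benzoyl]-2-(phenylseleninyl)octadecanoate F6.
   - F6 undergoes selenoxide syn elimination toward the only β-hydrogens and delivers 13 without amine, aldehyde or equilibrating conditions.

**Further compounds**

F1 | step 9 | (S)-5,8-bis(benzyloxy)-2-pentadecylchroman-4-one | CCCCCCCCCCCCCCC[C@H]1CC(=O)c2c(OCc3ccccc3)ccc(OCc3ccccc3)c2O1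
F2 | step 9 | (2S,4R)-5,8-bis(benzyloxy)-2-pentadecylchroman-4-ol | CCCCCCCCCCCCCCC[C@H]1C[C@@H](O)c2c(OCc3ccccc3)ccc(OCc3ccccc3)c2O1
F3 | step 8 | tert-butyl 3-[3,6-bis(benzyloxy)-2-hydroxyphenyl]-3-oxopropanoate | CC(C)(C)OC(=O)CC(=O)c1c(O)c(OCc2ccccc2)ccc1OCc1ccccc1
F4 | step 7 | tert-butyl 2-[3,6-bis(benzyloxy)-2-(tert-butyldimethylsilyloxy)benzoyl]octadecanoate (racemic) | CCCCCCCCCCCCCCCCC(C(=O)OC(C)(C)C)C(=O)c1c(O[Si](C)(C)C(C)(C)C)c(OCc2ccccc2)ccc1OCc1ccccc1
F5 | step 7 | tert-butyl 2-[3,6-bis(benzyloxy)-2-(tert-butyldimethylsilyloxy)benzoyl]-2-(phenylselanyl)octadecanoate (racemic) | CCCCCCCCCCCCCCCCC([Se]c1ccccc1)(C(=O)OC(C)(C)C)C(=O)c1c(O[Si](C)(C)C(C)(C)C)c(OCc2ccccc2)ccc1OCc1ccccc1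
F6 | step 7 | tert-butyl 2-[3,6-bis(benzyloxy)-2-(tert-butyldimethylsilyloxy)benzoyl]-2-(phenylseleninyl)octadecanoate (mixture of stereoisomers) | CCCCCCCCCCCCCCCCC([Se](=O)c1ccccc1)(C(=O)OC(C)(C)C)C(=O)c1c(O[Si](C)(C)C(C)(C)C)c(OCc2ccccc2)ccc1OCc1ccccc1
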